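**Plan**
- Locants: cyclohexane C5 (isopropenyl CH), C6 (lactone OCH), C7 (lactone CH), C8 (angelate CH), C9 (acetate CH), C10 (quaternary C); lactone carbons C11 and C12; exocyclic methylene C13.
- Enabling feature: on the cyclohexane ring C5–C10 the carbinol C8 is flanked by C7, which carries the two-carbon carboxyl arm C11–C12 trans to O8. This is the imprint of a C8 ketyl radical closing onto the β-carbon of a C7=C11–C12 enoate.
- Retrosynthetic cuts, in order: enol acetate C–O (back to a C10 ethynyl group), O9 acetate, C11=C13, lactone O6–C12, O8 angelate, ring bond C7–C8, then C5–C6 (allylboration) and C10–C(alkyne) (epoxide opening).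
- Forward: the chain C8–C9–C10–C5–C6–C7=C11–C12 is built linearly; the cyclohexane closes first (C7–C8), the γ-lactone second (O6–C12); methylenation, acetylation and Z-selective hydroacetoxylation finish.
- Stereochemistry: C9/C10 from Sharpless epoxidation of a Z allylic alcohol and invertive alkynylalane opening; C5/C6 from an anti-selective allylboration steered by C10; C7/C8 from the chair transition state of the radical closure; the Z enol acetate from ruthenium vinylidene catalysis.

Key step: step 17

Remark: aldehyde 1 and phosphonate 2 are taken to be purchasable; CIP descriptors are given with the locants defined above (up face of the ring: O6, O8, alkynyl; down face: isopropenyl, C11 arm, O9, C10 methyl).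

**Step 1**
Reactants: 1 2-[(4-methoxybenzyl)oxy]acetaldehyde; 2 ethyl 2-[bis(2,2,2-trifluoroethoxy)phosphoryl]propanoate
Product: 3 ethyl (Z)-4-[(4-methoxybenzyl)oxy]-2-methylbut-2-enoate
Conditions: KN(SiMe3)2, 18-crown-6, THF, −78 °C
Reagents that add atoms: none
Why: Still–Gennari modification of the Horner–Wadsworth–Emmons olefination: the electron-poor bis(trifluoroethyl) phosphonate collapses from the kinetic adduct before it can equilibrate, so the ester ends cis to the CH2OPMB group (Z), the geometry the later epoxide opening needs to relate C9 and C10 correctly.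

**Step 2**
Reactants: 3 Z enoate
Product: 4 (Z)-4-[(4-methoxybenzyl)oxy]-2-methylbut-2-en-1-ol
Conditions: i-Bu2AlH, CH2Cl2, −78 → 0 °C
Reagents that add atoms: none
Why: Ester reduction with i-Bu2AlH at low temperature gives the allylic alcohol by 1,2-hydride delivery without touching the Z alkene or the PMB ether.

**Step 3**
Reactants: 4 Z allylic alcohol
Product: 5 [(2R,3S)-3-{[(4-methoxybenzyl)oxy]methyl}-2-methyloxiran-2-yl]methanol
Conditions: Ti(OiPr)4 (0.2 equiv), D-(−)-diethyl tartrate (0.25 equiv), t-BuOOH, 4 Å MS, CH2Cl2, −20 °C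
Reagents that add atoms: tert-butyl hydroperoxide, CC(C)(C)OO
Why: Katsuki–Sharpless asymmetric epoxidation: the titanium complex of the (S,S)-tartrate delivers oxygen to the alkene face that makes the carbinol-bearing epoxide carbon R (the mirror image of the 2S outcome of the natural tartrate), which fixes C9 and the still-to-be-inverted C10 in one step.

**Step 4**
Reactants: 5 epoxy alcohol; 6 trimethylsilylacetylene
Product: 9 (2S,3R)-4-[(4-methoxybenzyl)oxy]-2-methyl-2-[(trimethylsilyl)ethynyl]butane-1,3-diol, via lithium (trimethylsilyl)acetylide 7 (not isolated), via diethyl[(trimethylsilyl)ethynyl]alane 8 (not isolated)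
Conditions: n-BuLi, toluene, 0 °C; Et2AlCl, 0 °C; then 5, 0 °C → rt (4 equiv of alane); aq. KNa tartrate
Reagents that add atoms: n-butyllithium, [Li]CCCC (lithium kept in 7 only); diethylaluminium chloride, CC[Al](Cl)CC (aluminium and ethyl groups kept in 8 only)
Why: Alkynylalane opening of a trisubstituted epoxy alcohol: aluminium activates the epoxide oxygen and the alkynyl group attacks the tertiary carbon C10 (the one that best supports positive charge, C9 being deactivated by its CH2OPMB neighbour) anti to the breaking C–O bond, so C10 is inverted into the quaternary centre (10S) while C9 keeps its oxygen (9R).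

**Step 5**
Reactants: 9 diol
Product: 10 (2R,3R)-3-hydroxy-4-[(4-methoxybenzyl)oxy]-2-methyl-2-[(trimethylsilyl)ethynyl]butanal
Conditions: TEMPO (10 mol%), PhI(OAc)2, CH2Cl2, rt
Reagents that add atoms: none
Why: TEMPO/PhI(OAc)2 oxidation runs through a bulky oxoammonium salt that oxidises the primary carbinol far faster than the neopentylic secondary one, and the aldehyde formed has no α-hydrogen, so it can neither epimerise nor eliminate.

**Step 6**
Reactants: 10 hydroxy aldehyde
Product: 11 (2R,3R)-3-[(tert-butyldimethylsilyl)oxy]-4-[(4-methoxybenzyl)oxy]-2-methyl-2-[(trimethylsilyl)ethynyl]butanal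
Conditions: TBSOTf, 2,6-lutidine, CH2Cl2, −78 → 0 °C
Reagents that add atoms: tert-butyldimethylsilyl trifluoromethanesulfonate, CC(C)(C)[Si](C)(C)OS(=O)(=O)C(F)(F)F
Why: Silylation with the triflate and a hindered pyridine base caps the crowded C9 hydroxyl as a bulky, non-chelating TBS ether and closes the retro-aldol pathway before any strong base is used.

**Step 7**
Reactants: 11 aldehyde; 12 triethyl 2-phosphonopropionate
Product: 13 ethyl (2E,4R,5R)-5-[(tert-butyldimethylsilyl)oxy]-6-[(4-methoxybenzyl)oxy]-2,4-dimethyl-4-[(trimethylsilyl)ethynyl]hex-2-enoate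
Conditions: NaH, THF, 0 → 45 °C
Reagents that add atoms: none
Why: Horner–Wadsworth–Emmons olefination with the stabilised α-methyl phosphonate under equilibrating conditions gives the E trisubstituted enoate (C10 trans to the ester), the α-quaternary aldehyde being non-enolisable so that only addition can occur.

**Step 8**
Reactants: 13 E enoate
Product: 14 (2E,4R,5R)-5-[(tert-butyldimethylsilyl)oxy]-6-[(4-methoxybenzyl)oxy]-2,4-dimethyl-4-[(trimethylsilyl)ethynyl]hex-2-en-1-ol
Conditions: i-Bu2AlH, CH2Cl2, −78 °C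
Reagents that add atoms: none
Why: 1,2-Reduction of the enoate with i-Bu2AlH gives the E allylic alcohol and leaves the silyl ether, the PMB ether and the silylalkyne untouched.

**Step 9**
Reactants: 14 allylic alcohol
Product: 15 (2E,4R,5R)-5-[(tert-butyldimethylsilyl)oxy]-6-[(4-methoxybenzyl)oxy]-2,4-dimethyl-4-[(trimethylsilyl)ethynyl]hex-2-en-1-yl acetate
Conditions: Ac2O, pyridine, DMAP (cat.), CH2Cl2, 0 °C → rt
Reagents that add atoms: acetic anhydride, CC(=O)OC(C)=O
Why: DMAP-catalysed acylation of the unhindered primary allylic alcohol installs the leaving group for palladium.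

**Step 10**
Reactants: 15 allylic acetate
Product: 16 pinacol (2E,4R,5R)-5-[(tert-butyldimethylsilyl)oxy]-6-[(4-methoxybenzyl)oxy]-2,4-dimethyl-4-[(trimethylsilyl)ethynyl]hex-2-en-1-ylboronate
Conditions: Pd2(dba)3 (3 mol%), B2pin2, DMSO, 50 °C
Reagents that add atoms: bis(pinacolato)diboron, CC1(C)OB(OC1(C)C)B1OC(C)(C)C(C)(C)O1
Why: Miyaura allylic borylation: zerovalent palladium ionises the acetate to a π-allyl complex that takes up the boryl group at its unhindered CH2 terminus, the bulky C10 substituent staying syn so that the E geometry is kept.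

**Step 11**
Reactants: 17 2,2-dimethoxyacetaldehyde (60% in water); 18 tert-butyl (triphenylphosphoranylidene)acetate
Product: 19 tert-butyl (E)-4,4-dimethoxybut-2-enoate
Conditions: CH2Cl2, rt
Reagents that add atoms: none
Why: Wittig olefination with a stabilised ylide gives the E enoate under thermodynamic control and tolerates the aqueous aldehyde solution.

**Step 12**
Reactants: 19 acetal
Product: 20 tert-butyl (E)-4-oxobut-2-enoate
Conditions: p-TsOH·H2O (cat.), acetone/H2O, rt; used freshly prepared
Reagents that add atoms: water, O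
Why: Mild acid-catalysed acetal hydrolysis frees the aldehyde while the tert-butyl ester, which needs much stronger acid, survives.

**Step 13**
Reactants: 16 allylboronate; 20 tert-butyl (E)-4-oxobut-2-enoate
Product: 22 tert-butyl (2E,4S,5S,6R,7R)-7-[(tert-butyldimethylsilyl)oxy]-4-hydroxy-8-[(4-methoxybenzyl)oxy]-6-methyl-5-(prop-1-en-2-yl)-6-[(trimethylsilyl)ethynyl]oct-2-enoate, via O6-pinacolboryl ether 21 (not isolated)
Conditions: toluene, rt → 45 °C; aq. NaHCO3
Reagents that add atoms: none
Why: Thermal allylboration through a closed chair transition state: the E allylboronate places C10 pseudo-equatorial and so gives the anti relation of C10 and O6, while A1,3 strain with the 2-methyl group turns the slim alkynyl substituent of C10 into the alkene plane, so that the aldehyde reaches C5 on the face opposite the bulky C9 silyloxy chain and sets C5 (S) and C6 (S) relative to C10.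

**Step 14**
Reactants: 22 homoallylic alcohol
Product: 23 tert-butyl (2E,4S,5S,6R,7R)-7-[(tert-butyldimethylsilyl)oxy]-8-[(4-methoxybenzyl)oxy]-6-methyl-5-(prop-1-en-2-yl)-4-[(triethylsilyl)oxy]-6-[(trimethylsilyl)ethynyl]oct-2-enoate
Conditions: TESOTf, 2,6-lutidine, CH2Cl2, −78 °C
Reagents that add atoms: triethylsilyl trifluoromethanesulfonate, CC[Si](CC)(CC)OS(=O)(=O)C(F)(F)F
Why: Silylation of the allylic secondary alcohol with the triflate gives a TES ether that survives the next four steps but is far more acid-labile than the TBS ether at O9, which later lets O6 alone be unmasked.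

**Step 15**
Reactants: 23 PMB ether
Product: 24 tert-butyl (2E,4S,5S,6R,7R)-7-[(tert-butyldimethylsilyl)oxy]-8-hydroxy-6-methyl-5-(prop-1-en-2-yl)-4-[(triethylsilyl)oxy]-6-[(trimethylsilyl)ethynyl]oct-2-enoate
Conditions: DDQ, CH2Cl2/pH 7 phosphate buffer, 0 °C
Reagents that add atoms: none
Why: Oxidative cleavage of the electron-rich PMB ether by DDQ (hydride abstraction, then hydrolysis of the oxocarbenium ion) in buffered wet CH2Cl2 spares the silyl ethers, the alkenes and the silylalkyne.

**Step 16**
Reactants: 24 primary alcohol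
Product: 25 tert-butyl (2E,4S,5S,6R,7R)-7-[(tert-butyldimethylsilyl)oxy]-6-methyl-8-oxo-5-(prop-1-en-2-yl)-4-[(triethylsilyl)oxy]-6-[(trimethylsilyl)ethynyl]oct-2-enoate
Conditions: Dess–Martin periodinane, NaHCO3, CH2Cl2, 0 °C → rt
Reagents that add atoms: none
Why: Dess–Martin oxidation under bicarbonate buffering gives the α-silyloxy aldehyde without epimerising C9 or moving the silyl group.

**Step 17**
Reactants: 25 acyclic α-silyloxy aldehyde γ-silyloxy E enoate
Product: 26 cyclohexanol (5S,6R,7R,8R,9R,10R): ring C5–C10 with C5 isopropenyl, C6 OTES, C7 CH2CO2t-Bu, free C8 OH, C9 OTBS, C10 methyl and (trimethylsilyl)ethynyl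
Conditions: SmI2 (2.5 equiv), t-BuOH (3 equiv), THF, −78 °C; aq. NH4Cl at −78 °C
Reagents that add atoms: none
Why: SmI2 (divalent samarium) gives one electron to the C8 aldehyde, the samarium-bound ketyl radical attacks the electron-poor β-carbon C7 of the enoate, and a second electron turns the C11 radical into a trivalent samarium enolate that tert-butanol protonates. The closest known reaction type is the SmI2-mediated ketyl–olefin cyclisation of aldehydes onto α,β-unsaturated esters, established for α-alkoxy aldehydes derived from sugars. The cyclohexane ring C5–C10 closes in the 6-exo-trig mode. C7 is set by a chair transition state in which the isopropenyl group at C5, the silyloxy groups at C6 and C9 and the alkynyl group at C10 are equatorial, so the E enoate lies pseudo-equatorial and the C11 arm ends trans to O6. C8 is set in the same chair, where the samarium-bound oxygen turns away from the ester dipole and avoids a 1,3-diaxial clash with the axial C10 methyl group, so O8 ends equatorial, trans to the C11 arm and to O9, the bulky TBS ether excluding chelation. The step needs ring closure to outrun both further reduction of the ketyl (which would expel the C9 silyloxy group) and lactonisation of the samarium alkoxide, which the fast closure of the quaternary-substituted chain, the low temperature and the tert-butyl ester secure, leaving O8 as the only free hydroxyl.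

**Step 18**
Reactants: 26 cyclohexanol; 27 angelic acid
Product: 29 O8-angelate of cyclohexanol 26 (5S,6R,7R,8R,9R,10R), via angelic 2,4,6-trichlorobenzoic anhydride 28 (not isolated)
Conditions: 27, 2,4,6-trichlorobenzoyl chloride, Et3N, toluene, rt; then 26, 80 °C
Reagents that add atoms: 2,4,6-trichlorobenzoyl chloride, O=C(Cl)c1c(Cl)cc(Cl)cc1Cl (atoms kept in 28 only)
Why: Yamaguchi esterification through the mixed anhydride, run without DMAP so that the Z geometry of the angeloyl group is not lost to reversible conjugate addition, acylates O8 because it is the only free hydroxyl.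

**Step 19**
Reactants: 29 angelate
Product: 31 trans-fused 6,12-γ-lactone (5S,6R,7S,8R,9R,10R) with O8 angelate; O9 TBS ether; C10 (trimethylsilyl)ethynyl, via hydroxy acid 30 (not isolated)
Conditions: CF3CO2H/CH2Cl2 (1:9), 0 °C → rt
Reagents that add atoms: none
Why: Acidolysis removes the labile TES ether at O6 and the tert-butyl ester while the neopentylic TBS ether at O9 and the silylalkyne resist, and the γ-hydroxy acid lactonises at once to the trans-fused γ-lactone because O6 and the C11–C12 arm are trans-diequatorial neighbours.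

**Step 20**
Reactants: 31 lactone
Product: 34 α-methylene lactone (C11=C13; 5S,6R,7S,8R,9R,10R), via Mannich base 32 (not isolated), via trimethylammonium iodide 33 (not isolated)
Conditions: LiN(SiMe3)2, THF, −78 °C; Me2N=CH2+ I−, −78 → 0 °C; MeI, rt; aq. NaHCO3, CH2Cl2
Reagents that add atoms: N,N-dimethylmethyleneiminium iodide (Eschenmoser's salt), C=[N+](C)C.[I-]; iodomethane, CI (methyl kept in 33 only)
Why: Enolate Mannich reaction with Eschenmoser's salt followed by quaternisation and E1cB elimination (α-methylenation of a lactone): the lactone CH2 is the only acidic α-position, since the angelate has no α-hydrogen and the alkyne is silyl-capped, and no existing stereocentre is enolisable.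

**Step 21**
Reactants: 34 α-methylene lactone
Product: 35 hydroxy alkyne (5S,6R,7S,8R,9R,10R): free O9–H and terminal ethynyl group at C10
Conditions: Bu4NF, AcOH (1:1), THF, 0 °C → rt
Reagents that add atoms: none
Why: Buffered TBAF desilylation: fluoride cleaves the Si–O bond at O9 and the Si–C(sp) bond of the alkyne, and acetic acid keeps the medium from moving the angeloyl group from O8 to O9 or adding to the methylene lactone.

**Step 22**
Reactants: 35 hydroxy alkyne
Product: 36 O9-acetate (5S,6R,7S,8R,9R,10R) with terminal ethynyl group at C10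
Conditions: Ac2O, pyridine, DMAP (cat.), CH2Cl2, 0 °C → rt
Reagents that add atoms: acetic anhydride, CC(=O)OC(C)=O
Why: DMAP-catalysed acetylation of the single remaining hydroxyl (O9) under weakly basic conditions leaves the angelate, the methylene lactone and the terminal alkyne intact.

**Step 23**
Reactants: 36 terminal alkyne
Product: 37 CNP0582479.1 (5S,6R,7S,8R,9R,10S)
Conditions: Ru(η3-CH2C(CH3)CH2)2(Ph2P(CH2)4PPh2) (5 mol%), AcOH (3 equiv), toluene, 65 °C
Reagents that add atoms: acetic acid, CC(=O)O
Why: Ruthenium-catalysed anti-Markovnikov hydro-oxycarbonylation of a terminal alkyne: the divalent ruthenium bis(methallyl) diphosphine complex converts the alkyne into a vinylidene, acetate adds to its terminal carbon and protonolysis releases the Z enol acetate, the quaternary C10 reinforcing the terminal regiochemistry.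

**Compound list**
1 | 2-[(4-methoxybenzyl)oxy]acetaldehyde | COc1ccc(COCC=O)cc1 | starting material
2 | ethyl 2-[bis(2,2,2-trifluoroethoxy)phosphoryl]propanoate | CCOC(=O)C(C)P(=O)(OCC(F)(F)F)OCC(F)(F)F | starting material
3 | ethyl (Z)-4-[(4-methoxybenzyl)oxy]-2-methylbut-2-enoate | CCOC(=O)/C(C)=C\COCc1ccc(OC)cc1 | intermediate
4 | (Z)-4-[(4-methoxybenzyl)oxy]-2-methylbut-2-en-1-ol | OC/C(C)=C\COCc1ccc(OC)cc1 | intermediate
5 | [(2R,3S)-3-{[(4-methoxybenzyl)oxy]methyl}-2-methyloxiran-2-yl]methanol | COc1ccc(COC[C@@H]2O[C@]2(C)CO)cc1 | intermediate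
6 | trimethylsilylacetylene | C#C[Si](C)(C)C | starting material
7 | lithium (trimethylsilyl)acetylide | [Li]C#C[Si](C)(C)C | intermediate
8 | diethyl[(trimethylsilyl)ethynyl]alane | CC[Al](CC)C#C[Si](C)(C)C | intermediate
9 | (2S,3R)-4-[(4-methoxybenzyl)oxy]-2-methyl-2-[(trimethylsilyl)ethynyl]butane-1,3-diol (9R,10S) | COc1ccc(COC[C@H](O)[C@@](C)(C#C[Si](C)(C)C)CO)cc1 | intermediate
10 | (2R,3R)-3-hydroxy-4-[(4-methoxybenzyl)oxy]-2-methyl-2-[(trimethylsilyl)ethynyl]butanal | COc1ccc(COC[C@H](O)[C@@](C)(C#C[Si](C)(C)C)C=O)cc1 | intermediate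
11 | (2R,3R)-3-[(tert-butyldimethylsilyl)oxy]-4-[(4-methoxybenzyl)oxy]-2-methyl-2-[(trimethylsilyl)ethynyl]butanal | COc1ccc(COC[C@H](O[Si](C)(C)C(C)(C)C)[C@@](C)(C#C[Si](C)(C)C)C=O)cc1 | intermediate
12 | triethyl 2-phosphonopropionate | CCOC(=O)C(C)P(=O)(OCC)OCC | starting material
13 | ethyl (2E,4R,5R)-5-[(tert-butyldimethylsilyl)oxy]-6-[(4-methoxybenzyl)oxy]-2,4-dimethyl-4-[(trimethylsilyl)ethynyl]hex-2-enoate | COc1ccc(COC[C@H](O[Si](C)(C)C(C)(C)C)[C@@](C)(C#C[Si](C)(C)C)/C=C(\C)C(=O)OCC)cc1 | intermediate
14 | (2E,4R,5R)-5-[(tert-butyldimethylsilyl)oxy]-6-[(4-methoxybenzyl)oxy]-2,4-dimethyl-4-[(trimethylsilyl)ethynyl]hex-2-en-1-ol | COc1ccc(COC[C@H](O[Si](C)(C)C(C)(C)C)[C@@](C)(C#C[Si](C)(C)C)/C=C(\C)CO)cc1 | intermediate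
15 | acetate of 14 | COc1ccc(COC[C@H](O[Si](C)(C)C(C)(C)C)[C@@](C)(C#C[Si](C)(C)C)/C=C(\C)COC(C)=O)cc1 | intermediate
16 | pinacol (2E,4R,5R)-allylboronate (Bpin in place of the acetoxy group of 15) | COc1ccc(COC[C@H](O[Si](C)(C)C(C)(C)C)[C@@](C)(C#C[Si](C)(C)C)/C=C(\C)CB2OC(C)(C)C(C)(C)O2)cc1 | intermediate
17 | 2,2-dimethoxyacetaldehyde | COC(OC)C=O | starting material
18 | tert-butyl (triphenylphosphoranylidene)acetate | CC(C)(C)OC(=O)C=P(c1ccccc1)(c1ccccc1)c1ccccc1 | starting material
19 | tert-butyl (E)-4,4-dimethoxybut-2-enoate | COC(OC)/C=C/C(=O)OC(C)(C)C | intermediate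
20 | tert-butyl (E)-4-oxobut-2-enoate | O=C/C=C/C(=O)OC(C)(C)C | intermediate
21 | O6-pinacolboryl ether of 22 | COc1ccc(COC[C@H](O[Si](C)(C)C(C)(C)C)[C@@](C)(C#C[Si](C)(C)C)[C@H](C(C)=C)[C@@H](OB2OC(C)(C)C(C)(C)O2)/C=C/C(=O)OC(C)(C)C)cc1 | intermediate
22 | tert-butyl (2E,4S,5S,6R,7R)-7-[(tert-butyldimethylsilyl)oxy]-4-hydroxy-8-[(4-methoxybenzyl)oxy]-6-methyl-5-(prop-1-en-2-yl)-6-[(trimethylsilyl)ethynyl]oct-2-enoate (5S,6S,9R,10R) | COc1ccc(COC[C@H](O[Si](C)(C)C(C)(C)C)[C@@](C)(C#C[Si](C)(C)C)[C@H](C(C)=C)[C@@H](O)/C=C/C(=O)OC(C)(C)C)cc1 | intermediate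
23 | O6-triethylsilyl ether of 22 | COc1ccc(COC[C@H](O[Si](C)(C)C(C)(C)C)[C@@](C)(C#C[Si](C)(C)C)[C@H](C(C)=C)[C@@H](O[Si](CC)(CC)CC)/C=C/C(=O)OC(C)(C)C)cc1 | intermediate
24 | C8 primary alcohol (PMB removed from 23) | OC[C@H](O[Si](C)(C)C(C)(C)C)[C@@](C)(C#C[Si](C)(C)C)[C@H](C(C)=C)[C@@H](O[Si](CC)(CC)CC)/C=C/C(=O)OC(C)(C)C | intermediate
25 | tert-butyl (2E,4S,5S,6R,7R)-7-[(tert-butyldimethylsilyl)oxy]-6-methyl-8-oxo-5-(prop-1-en-2-yl)-4-[(triethylsilyl)oxy]-6-[(trimethylsilyl)ethynyl]oct-2-enoate | O=C[C@H](O[Si](C)(C)C(C)(C)C)[C@@](C)(C#C[Si](C)(C)C)[C@H](C(C)=C)[C@@H](O[Si](CC)(CC)CC)/C=C/C(=O)OC(C)(C)C | intermediate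
26 | cyclohexanol (5S,6R,7R,8R,9R,10R): C5 isopropenyl, C6 OTES, C7 CH2CO2t-Bu, C8 OH, C9 OTBS, C10 methyl and (trimethylsilyl)ethynyl | O[C@H]1[C@H](O[Si](C)(C)C(C)(C)C)[C@@](C)(C#C[Si](C)(C)C)[C@H](C(C)=C)[C@@H](O[Si](CC)(CC)CC)[C@@H]1CC(=O)OC(C)(C)C | intermediate
27 | angelic acid, (Z)-2-methylbut-2-enoic acid | C/C=C(/C)C(=O)O | starting material
28 | angelic 2,4,6-trichlorobenzoic anhydride | C/C=C(/C)C(=O)OC(=O)c1c(Cl)cc(Cl)cc1Cl | intermediate
29 | O8-angelate of 26 (5S,6R,7R,8R,9R,10R) | C/C=C(/C)C(=O)O[C@H]1[C@H](O[Si](C)(C)C(C)(C)C)[C@@](C)(C#C[Si](C)(C)C)[C@H](C(C)=C)[C@@H](O[Si](CC)(CC)CC)[C@@H]1CC(=O)OC(C)(C)C | intermediate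
30 | hydroxy acid: 29 with free O6–H and C12 carboxylic acid | C/C=C(/C)C(=O)O[C@H]1[C@H](O[Si](C)(C)C(C)(C)C)[C@@](C)(C#C[Si](C)(C)C)[C@H](C(C)=C)[C@@H](O)[C@@H]1CC(=O)O | intermediate
31 | trans-fused 6,12-γ-lactone (5S,6R,7S,8R,9R,10R): C11 H2, O8 angelate, O9 TBS ether, C10 methyl and (trimethylsilyl)ethynyl, C5 isopropenyl | C1C(=O)O[C@H]2[C@H]1[C@@H](OC(=O)/C(C)=C\C)[C@H](O[Si](C)(C)C(C)(C)C)[C@@](C)(C#C[Si](C)(C)C)[C@@H]2C(=C)C | intermediate
32 | Mannich base: 31 with CH2NMe2 at C11 (both C11 epimers) | CN(C)CC1C(=O)O[C@H]2[C@H]1[C@@H](OC(=O)/C(C)=C\C)[C@H](O[Si](C)(C)C(C)(C)C)[C@@](C)(C#C[Si](C)(C)C)[C@@H]2C(=C)C | intermediate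
33 | trimethylammonium iodide of 32 | C[N+](C)(C)CC1C(=O)O[C@H]2[C@H]1[C@@H](OC(=O)/C(C)=C\C)[C@H](O[Si](C)(C)C(C)(C)C)[C@@](C)(C#C[Si](C)(C)C)[C@@H]2C(=C)C.[I-] | intermediate
34 | α-methylene lactone (C11=C13), otherwise as 31 | C=C1C(=O)O[C@H]2[C@H]1[C@@H](OC(=O)/C(C)=C\C)[C@H](O[Si](C)(C)C(C)(C)C)[C@@](C)(C#C[Si](C)(C)C)[C@@H]2C(=C)C | intermediate
35 | hydroxy alkyne: 34 with free O9–H and ethynyl at C10 | C=C1C(=O)O[C@H]2[C@H]1[C@@H](OC(=O)/C(C)=C\C)[C@H](O)[C@@](C)(C#C)[C@@H]2C(=C)C | intermediate
36 | O9-acetate of 35 | C=C1C(=O)O[C@H]2[C@H]1[C@@H](OC(=O)/C(C)=C\C)[C@H](OC(C)=O)[C@@](C)(C#C)[C@@H]2C(=C)C | intermediate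
37 | CNP0582479.1 (5S,6R,7S,8R,9R,10S): 8-O-angeloyl, 9-O-acetyl, C10 (Z)-2-acetoxyvinyl α-methylene-γ-lactone | C=C1C(=O)O[C@H]2[C@H]1[C@@H](OC(=O)/C(C)=C\C)[C@H](OC(C)=O)[C@@](C)(/C=C\OC(C)=O)[C@@H]2C(=C)C | target

**Step count**
Total: 23 steps. Longest linear sequence: 21 steps (steps 1–10 and 13–23, from aldehyde 1); steps 11–12 form the short branch to aldehyde 20.

**Steps most likely to fail**

Step 13 (allylboration). The two faces of C5 are told apart only by the resting conformation of the neighbouring quaternary C10, and transfer of this neopentylic carbon from a pinacol boronate is slow, so facial selectivity may be poor and the sensitive enal may degrade before it is consumed. The fallback replaces substrate control by reagent control with a more reactive boron ester. It sets out from allylic alcohol 14: palladium-catalysed borylation with B2(OH)4 (Pd(MeCN)4(BF4)2 cat., DMSO/MeOH) should give the allylboronic acid F1, and esterification with D-(−)-diisopropyl tartrate over MgSO4 the (S,S)-tartrate allylboronate F2. This Roush-type reagent should react with 20 in toluene over 4 Å sieves at −78 °C, the (S,S)-tartrate steering the allyl group to the Re face of the formyl group that the route requires; hydrolysis of the tartrate borate F3 on work-up returns to the route at 22.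

Step 17 (key cyclisation). The ketyl may add through a chelated or boat-like arrangement that places O8 cis to the C11 arm, that is, poor facial selectivity at the ketyl carbon. The fallback keeps the ring closure and corrects C8 afterwards. It sets out from 25: the 8-epimeric cyclohexanol F4 (axial O8) formed in the cyclisation is esterified under Mitsunobu conditions (PPh3, diisopropyl azodicarboxylate, angelic acid 27, toluene, 0 °C → rt). Backside displacement of an axial oxyphosphonium group is the favourable case for SN2 on a cyclohexane, and it installs the angelate with inversion, returning to the route at 29.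

Step 23 (hydroacetoxylation). Vinylidene formation may be slow at an alkyne flanked by a quaternary carbon, so that Markovnikov addition, E-isomer formation or cycloisomerisation of the 1,5-enyne (alkyne plus C5 isopropenyl) competes, and the enol acetate may suffer at the temperature required. The fallback builds the C–O bond by stereospecific copper coupling instead. It sets out from 36: rhodium-catalysed trans-hydroboration ([Rh(cod)Cl]2, P(i-Pr)3, Et3N, pinacolborane) should give the (Z)-alkenyl pinacol boronate F5, and KHF2 in aqueous methanol the potassium (Z)-alkenyltrifluoroborate F6. Oxidative Chan–Lam-type coupling of F6 with acetate (Cu(OAc)2, DMAP, 4 Å MS, air, MeCN) proceeds with retention of alkene geometry and returns to the route at 37.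

**Further compounds**
F1 | step 13 | allylboronic acid: B(OH)2 in place of the hydroxyl of 14 | COc1ccc(COC[C@H](O[Si](C)(C)C(C)(C)C)[C@@](C)(C#C[Si](C)(C)C)/C=C(\C)CB(O)O)cc1
F2 | step 13 | (S,S)-diisopropyl tartrate ester of allylboronic acid F1 | COc1ccc(COC[C@H](O[Si](C)(C)C(C)(C)C)[C@@](C)(C#C[Si](C)(C)C)/C=C(\C)CB2O[C@H](C(=O)OC(C)C)[C@@H](C(=O)OC(C)C)O2)cc1
F3 | step 13 | O6-boryl ether of 22 with the (S,S)-diisopropyl tartrate boron unit | COc1ccc(COC[C@H](O[Si](C)(C)C(C)(C)C)[C@@](C)(C#C[Si](C)(C)C)[C@H](C(C)=C)[C@@H](OB2O[C@H](C(=O)OC(C)C)[C@@H](C(=O)OC(C)C)O2)/C=C/C(=O)OC(C)(C)C)cc1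
F4 | step 17 | 8-epimer of cyclohexanol 26 (axial O8, cis to the C11 arm) | O[C@@H]1[C@H](O[Si](C)(C)C(C)(C)C)[C@@](C)(C#C[Si](C)(C)C)[C@H](C(C)=C)[C@@H](O[Si](CC)(CC)CC)[C@@H]1CC(=O)OC(C)(C)C
F5 | step 23 | (Z)-alkenyl pinacol boronate: Bpin in place of the enol acetoxy group of 37 | C=C1C(=O)O[C@H]2[C@H]1[C@@H](OC(=O)/C(C)=C\C)[C@H](OC(C)=O)[C@@](C)(/C=C\B3OC(C)(C)C(C)(C)O3)[C@@H]2C(=C)C
F6 | step 23 | potassium (Z)-alkenyltrifluoroborate derived from F5 | C=C1C(=O)O[C@H]2[C@H]1[C@@H](OC(=O)/C(C)=C\C)[C@H](OC(C)=O)[C@@](C)(/C=C\[B-](F)(F)F)[C@@H]2C(=C)C.[K+]
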